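**Retrosynthetic overview**

1. Cyclolinteinone is ring A, a cyclohex-2-enone (C1 carbonyl, C2 enone CH, C3 methyl-bearing enone carbon, C4 quaternary carbon, C5 CH(CH3), C6 CH2), with a C14 (E,E)-dienyl chain on C4 that ends in a 4-substituted furan-2(5H)-one.
2. Enabling feature: in ring A the C1 carbonyl is para to quaternary C4, the C5 methyl is ortho to C4, and the C2=C3(CH3) enone is the conjugated tautomer of an exocyclic methylene on C3. With an ester on C4 in place of the chain, ring A is the adduct of a 2-silyloxy-(E)-penta-1,3-diene (C2, C1, C6, C5) and a 2-methylallenoate (C3, C4).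
3. Key disconnection: a catalytic enantioselective Diels–Alder reaction joins C2 to C3 and C5 to C4 and sets both stereocentres; acid work-up in the same flask frees the ketone and moves the alkene into conjugation.
4. Side chain: ester to vinyl group, then three hydroboration/B-alkyl Suzuki couplings, two with (E)-4-iodopenta-1,3-diene (one C5 unit each, alkene geometry carried in by the iodide) and one with 4-bromofuran-2(5H)-one.
5. Ring order: ring A is built first (step 2); the butenolide ring is bought and attached last (step 12); ketal removal ends the route.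

Key step: step 2

Remark on the target: the SMILES is read as (4R,5R) in the ring numbering above ((1R,6R) in the systematic name), i.e. the C4 and C5 methyls trans and the side chain cis to the C5 methyl.

Assumption: the facial sense of the oxazaborolidinium catalyst with the α-methyl allenoate is taken by analogy with acrylate esters. The (S)-catalyst is written; the (R)-catalyst would be used without other change if the first run shows the opposite sense.

**Route**

Step 1
Reactants: 1 (E)-pent-3-en-2-one
Product: 2 triisopropyl{[(3E)-penta-1,3-dien-2-yl]oxy}silane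
Conditions: [(CH3)2CH]3SiOSO2CF3, Et3N, CH2Cl2, 0 °C
Reagents that add atoms: triisopropylsilyl trifluoromethanesulfonate, CC(C)[Si](C(C)C)(C(C)C)OS(=O)(=O)C(F)(F)F
Why: Soft enolisation (silyl enol ether formation): the silyl triflate activates the carbonyl group and triethylamine removes a proton from the acetyl methyl group, which should give the cross-conjugated 2-silyloxy diene with the (E)-alkene unchanged.

Step 2
Reactants: 2 triisopropyl{[(3E)-penta-1,3-dien-2-yl]oxy}silane; 3 ethyl 2-methylbuta-2,3-dienoate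
Product: 6 ethyl (1R,6R)-1,2,6-trimethyl-4-oxocyclohex-2-ene-1-carboxylate, via silyl enol ether cycloadduct 4 (not isolated), via methylene ketone 5 (not isolated)
Conditions: (S)-1-(2-methylphenyl)-3,3-diphenyltetrahydro-1H,3H-pyrrolo[1,2-c][1,3,2]oxazaborole (20 mol %), HN(SO2CF3)2 (18 mol %), CH2Cl2, −78 → −20 °C; then 2 M HCl, THF, 23 → 40 °C
Reagents that add atoms: none
Why: Proposed new method: the protonated oxazaborolidine binds the ester carbonyl of 3 and lowers the LUMO of its conjugated C=C bond (largest coefficient on the central allene carbon), so that diene 2 adds through its CH2 terminus (largest HOMO coefficient, the 2-silyloxy group and the terminal methyl polarising in the same sense) in a concerted asynchronous [4+2] cycloaddition; the closest known reaction types are the oxazaborolidinium-catalysed Diels–Alder reaction of 2-silyloxydienes with acrylate esters, the enantioselective [2+2] cycloaddition of allenoates under the same catalysts and the thermal Diels–Alder reaction of allenoates at their conjugated double bond. Ring A is closed by suprafacial [4+2] addition of the four-carbon unit C2–C1–C6–C5 to the two-carbon unit C3–C4, with bonds C2–C3 and C4–C5 formed in the same event. The relative configuration of quaternary C4 and of C5 follows from the (E)-geometry of the diene and the endo position of the boron-bound ester, which puts the ester cis to the C5 methyl and the two ring methyls trans; the absolute configuration is set by the catalyst, whose aryl group shields one face of the bound allenoate. The step needs regioselectivity (secured by the matched polarisation, siloxy para and methyl ortho to the ester), endo selectivity (ester against methyl on the same carbon, reinforced by Lewis acid binding), facial selectivity (catalyst) and chemoselectivity for the conjugated C=C bond of the allene (the only activated one). Aqueous acid then cleaves the silyl enol ether of 4, and the exocyclic alkene of 5 moves into conjugation with the new ketone to give the β-methyl enone; C4 is quaternary and C5 is not enolisable, so neither stereocentre can be lost.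

Step 3
Reactants: 6 ethyl (1R,6R)-1,2,6-trimethyl-4-oxocyclohex-2-ene-1-carboxylate
Product: 7 ethyl (8R,9R)-7,8,9-trimethyl-1,4-dioxaspiro[4.5]dec-6-ene-8-carboxylate
Conditions: (CH3)3SiOCH2CH2OSi(CH3)3, (CH3)3SiOSO2CF3 (5 mol %), CH2Cl2, −78 → −20 °C; pyridine quench
Reagents that add atoms: 1,2-bis(trimethylsilyloxy)ethane, C[Si](C)(C)OCCO[Si](C)(C)C
Why: Silyl-triflate-catalysed ketalisation with the bis-silyl ether of ethylene glycol runs at low temperature without free protic acid, so the dioxolane should form with the C=C bond left in place and the stereocentres untouched.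

Step 4
Reactants: 7 ethyl (8R,9R)-7,8,9-trimethyl-1,4-dioxaspiro[4.5]dec-6-ene-8-carboxylate
Product: 8 [(8R,9R)-7,8,9-trimethyl-1,4-dioxaspiro[4.5]dec-6-en-8-yl]methanol
Conditions: LiAlH4, THF, 0 °C → rt
Reagents that add atoms: none
Why: Hydride reduction of the ester by LiAlH4; the ketal masks the ketone, and the hindered ester on the quaternary carbon should still be reduced at room temperature.

Step 5
Reactants: 8 [(8R,9R)-7,8,9-trimethyl-1,4-dioxaspiro[4.5]dec-6-en-8-yl]methanol
Product: 9 (8R,9R)-7,8,9-trimethyl-1,4-dioxaspiro[4.5]dec-6-ene-8-carbaldehyde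
Conditions: (C3H7)4N[RuO4] (5 mol %), N-methylmorpholine N-oxide, 4 Å molecular sieves, CH2Cl2, rt
Reagents that add atoms: none
Why: Perruthenate-catalysed (Ley–Griffith) oxidation under neutral conditions spares the acid-labile allylic ketal, and the aldehyde has no α-hydrogen, so the quaternary centre cannot epimerise.

Step 6
Reactants: 9 (8R,9R)-7,8,9-trimethyl-1,4-dioxaspiro[4.5]dec-6-ene-8-carbaldehyde
Product: 10 (8R,9R)-8-ethenyl-7,8,9-trimethyl-1,4-dioxaspiro[4.5]dec-6-ene
Conditions: CH3P(C6H5)3Br, KOC(CH3)3, THF, 0 °C → rt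
Reagents that add atoms: methyltriphenylphosphonium bromide, C[P+](c1ccccc1)(c1ccccc1)c1ccccc1.[Br-]
Why: Wittig methylenation; the small unstabilised ylide should add even to the hindered aldehyde, which cannot enolise.

Step 7
Reactants: 11 but-2-yn-1-ol
Product: 13 (2E)-3-iodobut-2-en-1-ol, via alkenylzirconocene 12 (not isolated)
Conditions: (C5H5)2Zr(H)Cl (2.2 equiv), THF, rt; then I2, 0 °C
Reagents that add atoms: iodine, II; chlorohydridobis(cyclopentadienyl)zirconium, [H][Zr](Cl)(C1C=CC=C1)C1C=CC=C1 (zirconium is carried only by intermediate 12)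
Why: Hydrozirconation–iodination: the first equivalent of the hydride forms the zirconium alkoxide, the second adds syn across the alkyne with zirconium on the less hindered methyl-bearing carbon, and iodine cleaves the C–Zr bond with retention, which fixes the (E)-geometry.

Step 8
Reactants: 13 (2E)-3-iodobut-2-en-1-ol
Product: 14 (2E)-3-iodobut-2-enal
Conditions: MnO2, CH2Cl2, rt
Reagents that add atoms: none
Why: Allylic oxidation with MnO2 is selective for the allylic alcohol and does not touch the vinyl iodide or its geometry.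

Step 9
Reactants: 14 (2E)-3-iodobut-2-enal
Product: 15 (3E)-4-iodopenta-1,3-diene
Conditions: CH3P(C6H5)3Br, KOC(CH3)3, Et2O, −78 → 0 °C; product kept as a solution
Reagents that add atoms: methyltriphenylphosphonium bromide, C[P+](c1ccccc1)(c1ccccc1)c1ccccc1.[Br-]
Why: Wittig methylenation of the enal at low temperature leaves the geometry of the vinyl iodide unchanged; the volatile diene is carried on in solution.

Step 10
Reactants: 10 (8R,9R)-8-ethenyl-7,8,9-trimethyl-1,4-dioxaspiro[4.5]dec-6-ene; 15 (3E)-4-iodopenta-1,3-diene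
Product: 17 (8R,9R)-7,8,9-trimethyl-8-[(3E)-3-methylhexa-3,5-dien-1-yl]-1,4-dioxaspiro[4.5]dec-6-ene, via alkylborane 16 (not isolated)
Conditions: 9-BBN, THF, rt; then 15, [1,1'-bis(diphenylphosphino)ferrocene]dichloropalladium (5 mol %), As(C6H5)3, 3 M aq NaOH, THF/DMF, 50 °C
Reagents that add atoms: 9-borabicyclo[3.3.1]nonane, B1C2CCCC1CCC2 (boron is carried only by intermediate 16)
Why: B-alkyl Suzuki–Miyaura coupling: 9-BBN adds anti-Markovnikov to the monosubstituted vinyl group only (the trisubstituted ring alkene is inert), and the sp3–sp2 coupling proceeds with retention at the alkenyl iodide, so the (E)-trisubstituted alkene comes from 15.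

Step 11
Reactants: 17 (8R,9R)-7,8,9-trimethyl-8-[(3E)-3-methylhexa-3,5-dien-1-yl]-1,4-dioxaspiro[4.5]dec-6-ene; 15 (3E)-4-iodopenta-1,3-diene
Product: 19 (8R,9R)-8-[(3E,7E)-3,7-dimethyldeca-3,7,9-trien-1-yl]-7,8,9-trimethyl-1,4-dioxaspiro[4.5]dec-6-ene, via alkylborane 18 (not isolated)
Conditions: 9-BBN (1.05 equiv), THF, 0 °C → rt; then 15, [1,1'-bis(diphenylphosphino)ferrocene]dichloropalladium (5 mol %), As(C6H5)3, 3 M aq NaOH, THF/DMF, 50 °C
Reagents that add atoms: 9-borabicyclo[3.3.1]nonane, B1C2CCCC1CCC2 (boron is carried only by intermediate 18)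
Why: B-alkyl Suzuki–Miyaura coupling: in the conjugated diene 9-BBN should attack only the unsubstituted terminal carbon (least hindered position, trisubstituted alkenes inert), which gives the homoallylic borane and, after coupling with retention, the second (E)-alkene.

Step 12
Reactants: 19 (8R,9R)-8-[(3E,7E)-3,7-dimethyldeca-3,7,9-trien-1-yl]-7,8,9-trimethyl-1,4-dioxaspiro[4.5]dec-6-ene; 20 4-bromofuran-2(5H)-one
Product: 22 4-{(3E,7E)-4,8-dimethyl-10-[(8R,9R)-7,8,9-trimethyl-1,4-dioxaspiro[4.5]dec-6-en-8-yl]deca-3,7-dien-1-yl}furan-2(5H)-one, via alkylborane 21 (not isolated)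
Conditions: 9-BBN (1.05 equiv), THF, 0 °C → rt; then 20, [1,1'-bis(diphenylphosphino)ferrocene]dichloropalladium (5 mol %), As(C6H5)3, aq K3PO4, DMF, rt
Reagents that add atoms: 9-borabicyclo[3.3.1]nonane, B1C2CCCC1CCC2 (boron is carried only by intermediate 21)
Why: B-alkyl Suzuki–Miyaura coupling: the terminal diene carbon is hydroborated as in step 11, the bromobutenolide is a vinylogous acyl bromide that should undergo fast oxidative addition, and the mild phosphate base at room temperature should spare the lactone.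

Step 13
Reactants: 22 4-{(3E,7E)-4,8-dimethyl-10-[(8R,9R)-7,8,9-trimethyl-1,4-dioxaspiro[4.5]dec-6-en-8-yl]deca-3,7-dien-1-yl}furan-2(5H)-one
Product: 23 cyclolinteinone, 4-{(3E,7E)-4,8-dimethyl-10-[(1R,6R)-1,2,6-trimethyl-4-oxocyclohex-2-en-1-yl]deca-3,7-dien-1-yl}furan-2(5H)-one
Conditions: pyridinium p-toluenesulfonate (cat.), acetone/H2O, rt
Reagents that add atoms: water, O
Why: Acid-catalysed hydrolysis of the labile allylic dioxolane returns the conjugated enone; the mild acid should leave the trisubstituted alkenes and the butenolide untouched, and neither stereocentre is epimerisable.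

**Compound list**

1 | (E)-pent-3-en-2-one | C/C=C/C(C)=O | starting material
2 | triisopropyl{[(3E)-penta-1,3-dien-2-yl]oxy}silane | C/C=C/C(=C)O[Si](C(C)C)(C(C)C)C(C)C | intermediate
3 | ethyl 2-methylbuta-2,3-dienoate | C=C=C(C)C(=O)OCC | starting material
4 | ethyl (1R,2R)-1,2-dimethyl-6-methylidene-4-[(triisopropylsilyl)oxy]cyclohex-3-ene-1-carboxylate | C=C1CC(O[Si](C(C)C)(C(C)C)C(C)C)=C[C@@H](C)[C@@]1(C)C(=O)OCC | intermediate (not isolated)
5 | ethyl (1R,2R)-1,2-dimethyl-6-methylidene-4-oxocyclohexane-1-carboxylate | C=C1CC(=O)C[C@@H](C)[C@@]1(C)C(=O)OCC | intermediate (not isolated)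
6 | ethyl (1R,6R)-1,2,6-trimethyl-4-oxocyclohex-2-ene-1-carboxylate | CC1=CC(=O)C[C@@H](C)[C@@]1(C)C(=O)OCC | intermediate
7 | ethyl (8R,9R)-7,8,9-trimethyl-1,4-dioxaspiro[4.5]dec-6-ene-8-carboxylate | CC1=CC2(OCCO2)C[C@@H](C)[C@@]1(C)C(=O)OCC | intermediate
8 | [(8R,9R)-7,8,9-trimethyl-1,4-dioxaspiro[4.5]dec-6-en-8-yl]methanol | CC1=CC2(OCCO2)C[C@@H](C)[C@@]1(C)CO | intermediate
9 | (8R,9R)-7,8,9-trimethyl-1,4-dioxaspiro[4.5]dec-6-ene-8-carbaldehyde | CC1=CC2(OCCO2)C[C@@H](C)[C@@]1(C)C=O | intermediate
10 | (8R,9R)-8-ethenyl-7,8,9-trimethyl-1,4-dioxaspiro[4.5]dec-6-ene | CC1=CC2(OCCO2)C[C@@H](C)[C@@]1(C)C=C | intermediate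
11 | but-2-yn-1-ol | CC#CCO | starting material
12 | chloro{(2E)-4-[chlorobis(cyclopentadienyl)zirconiooxy]but-2-en-2-yl}bis(cyclopentadienyl)zirconium | C/C(=C\CO[Zr](Cl)(C1C=CC=C1)C1C=CC=C1)[Zr](Cl)(C1C=CC=C1)C1C=CC=C1 | intermediate (not isolated)
13 | (2E)-3-iodobut-2-en-1-ol | C/C(I)=C\CO | intermediate
14 | (2E)-3-iodobut-2-enal | C/C(I)=C\C=O | intermediate
15 | (3E)-4-iodopenta-1,3-diene | C/C(I)=C\C=C | intermediate
16 | 9-{2-[(8R,9R)-7,8,9-trimethyl-1,4-dioxaspiro[4.5]dec-6-en-8-yl]ethyl}-9-borabicyclo[3.3.1]nonane | CC1=CC2(OCCO2)C[C@@H](C)[C@@]1(C)CCB1C2CCCC1CCC2 | intermediate (not isolated)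
17 | (8R,9R)-7,8,9-trimethyl-8-[(3E)-3-methylhexa-3,5-dien-1-yl]-1,4-dioxaspiro[4.5]dec-6-ene | CC1=CC2(OCCO2)C[C@@H](C)[C@@]1(C)CC/C(C)=C/C=C | intermediate
18 | 9-{(3E)-4-methyl-6-[(8R,9R)-7,8,9-trimethyl-1,4-dioxaspiro[4.5]dec-6-en-8-yl]hex-3-en-1-yl}-9-borabicyclo[3.3.1]nonane | CC1=CC2(OCCO2)C[C@@H](C)[C@@]1(C)CC/C(C)=C/CCB1C2CCCC1CCC2 | intermediate (not isolated)
19 | (8R,9R)-8-[(3E,7E)-3,7-dimethyldeca-3,7,9-trien-1-yl]-7,8,9-trimethyl-1,4-dioxaspiro[4.5]dec-6-ene | CC1=CC2(OCCO2)C[C@@H](C)[C@@]1(C)CC/C(C)=C/CC/C(C)=C/C=C | intermediate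
20 | 4-bromofuran-2(5H)-one | BrC1=CC(=O)OC1 | starting material
21 | 9-{(3E,7E)-4,8-dimethyl-10-[(8R,9R)-7,8,9-trimethyl-1,4-dioxaspiro[4.5]dec-6-en-8-yl]deca-3,7-dien-1-yl}-9-borabicyclo[3.3.1]nonane | CC1=CC2(OCCO2)C[C@@H](C)[C@@]1(C)CC/C(C)=C/CC/C(C)=C/CCB1C2CCCC1CCC2 | intermediate (not isolated)
22 | 4-{(3E,7E)-4,8-dimethyl-10-[(8R,9R)-7,8,9-trimethyl-1,4-dioxaspiro[4.5]dec-6-en-8-yl]deca-3,7-dien-1-yl}furan-2(5H)-one | CC1=CC2(OCCO2)C[C@@H](C)[C@@]1(C)CC/C(C)=C/CC/C(C)=C/CCC1=CC(=O)OC1 | intermediate
23 | cyclolinteinone, 4-{(3E,7E)-4,8-dimethyl-10-[(1R,6R)-1,2,6-trimethyl-4-oxocyclohex-2-en-1-yl]deca-3,7-dien-1-yl}furan-2(5H)-one | CC1=CC(=O)C[C@@H](C)[C@@]1(C)CC/C(C)=C/CC/C(C)=C/CCC1=CC(=O)OC1 | target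

**Step count**

Total: 13 steps. Longest linear sequence: 10 steps (steps 1–6, then 10–13); steps 7–9 make the C5 building block 15, which is used twice.

**Steps most likely to fail**

Step 2 (proposed new method). What may go wrong: insufficient facial or endo selectivity in the cycloaddition, protodesilylation of the diene by the acidic catalyst before it reacts, or a stepwise Mukaiyama–Michael course that stops at an acyclic adduct. Fallback, by known chemistry (catalytic asymmetric Robinson annulation), sets out from 1 and comes back at 6. Iminium activation of 1 by 9-amino-9-deoxy-epi-quinine with an acid co-catalyst and Michael addition of commercial ethyl 2-methyl-3-oxobutanoate (CCOC(=O)C(C)C(C)=O) should give ethyl (2R,3R)-2-acetyl-2,3-dimethyl-5-oxohexanoate F1, with the C4–C5 bond in place. Pyrrolidine and acetic acid should then form the enamine of the unhindered methyl ketone, which closes onto the acetyl group next to the quaternary carbon (the C2–C3 bond), and dehydration gives 6. The quinidine-derived pseudo-enantiomer of the amine would be taken if the sense is opposite. The relative configuration is less predictable here than in the cycloaddition, so the diastereomer with the ester trans to the ring methyl, if formed, would be removed by chromatography at the stage of 6.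

Step 11. What may go wrong: loss of regio- and chemoselectivity in the hydroboration of the conjugated diene (attack at the internal position, double hydroboration), which would give isomeric boranes. Fallback sets out from 10 (through its borane 16, which is unproblematic) and comes back at 19, bypassing diene 17. Commercial pent-3-yn-1-ol (CC#CCCO) is converted by hydrozirconation–iodination ((C5H5)2Zr(H)Cl, then I2) into (3E)-4-iodopent-3-en-1-ol F2. Suzuki coupling of 16 with F2 should give (3E)-4-methyl-6-[(8R,9R)-7,8,9-trimethyl-1,4-dioxaspiro[4.5]dec-6-en-8-yl]hex-3-en-1-ol F3. Iodination (P(C6H5)3, I2, imidazole) gives (8R,9R)-8-[(3E)-6-iodo-3-methylhex-3-en-1-yl]-7,8,9-trimethyl-1,4-dioxaspiro[4.5]dec-6-ene F4. Zinc insertion (Zn, LiCl, THF) gives iodo{(3E)-4-methyl-6-[(8R,9R)-7,8,9-trimethyl-1,4-dioxaspiro[4.5]dec-6-en-8-yl]hex-3-en-1-yl}zinc F5, and Negishi coupling of F5 with 15 (Pd[P(C6H5)3]4, THF) gives 19. The sp3 metal is thus made from an alkyl iodide and not from a diene.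

Step 12. What may go wrong: base-induced ring opening or γ-deprotonation of the bromobutenolide and of the product during the cross-coupling. Fallback sets out from 21 and comes back at 22; the lactone is made after the coupling. Suzuki coupling of 21 with commercial 3-bromofuran (Brc1ccoc1) should give 3-{(3E,7E)-4,8-dimethyl-10-[(8R,9R)-7,8,9-trimethyl-1,4-dioxaspiro[4.5]dec-6-en-8-yl]deca-3,7-dien-1-yl}furan F6. Photooxygenation (O2, light, rose bengal C20H2Cl4I4Na2O5, diisopropylethylamine, CH2Cl2, −78 °C), in which the furan reacts far faster than the trisubstituted alkenes and the hindered base directs the opening of the endoperoxide, should give 5-hydroxy-4-{(3E,7E)-4,8-dimethyl-10-[(8R,9R)-7,8,9-trimethyl-1,4-dioxaspiro[4.5]dec-6-en-8-yl]deca-3,7-dien-1-yl}furan-2(5H)-one F7 (both epimers at the hydroxylated carbon). NaBH4 reduction of the masked aldehyde and lactonisation on mild acidification give 22.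

**Further compounds**

F1 | step 2 | ethyl (2R,3R)-2-acetyl-2,3-dimethyl-5-oxohexanoate | CC(=O)C[C@@H](C)[C@@](C(C)=O)(C)C(=O)OCC
F2 | step 11 | (3E)-4-iodopent-3-en-1-ol | C/C(I)=C\CCO
F3 | step 11 | (3E)-4-methyl-6-[(8R,9R)-7,8,9-trimethyl-1,4-dioxaspiro[4.5]dec-6-en-8-yl]hex-3-en-1-ol | CC1=CC2(OCCO2)C[C@@H](C)[C@@]1(C)CC/C(C)=C/CCO
F4 | step 11 | (8R,9R)-8-[(3E)-6-iodo-3-methylhex-3-en-1-yl]-7,8,9-trimethyl-1,4-dioxaspiro[4.5]dec-6-ene | CC1=CC2(OCCO2)C[C@@H](C)[C@@]1(C)CC/C(C)=C/CCI
F5 | step 11 | iodo{(3E)-4-methyl-6-[(8R,9R)-7,8,9-trimethyl-1,4-dioxaspiro[4.5]dec-6-en-8-yl]hex-3-en-1-yl}zinc | CC1=CC2(OCCO2)C[C@@H](C)[C@@]1(C)CC/C(C)=C/CC[Zn]I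
F6 | step 12 | 3-{(3E,7E)-4,8-dimethyl-10-[(8R,9R)-7,8,9-trimethyl-1,4-dioxaspiro[4.5]dec-6-en-8-yl]deca-3,7-dien-1-yl}furan | CC1=CC2(OCCO2)C[C@@H](C)[C@@]1(C)CC/C(C)=C/CC/C(C)=C/CCc1ccoc1
F7 | step 12 | 5-hydroxy-4-{(3E,7E)-4,8-dimethyl-10-[(8R,9R)-7,8,9-trimethyl-1,4-dioxaspiro[4.5]dec-6-en-8-yl]deca-3,7-dien-1-yl}furan-2(5H)-one | CC1=CC2(OCCO2)C[C@@H](C)[C@@]1(C)CC/C(C)=C/CC/C(C)=C/CCC1=CC(=O)OC1O
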